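The easy step came first: I divided how fast partner takes the left-handed substrate by how fast it takes the right-handed one, at equal amounts of each.

common to all: left-handed substrate 0.10 M; partner 2.20 equiv; right-handed substrate 0.10 M; time 15 min
- Saturday's: at 60 °C until 5.0 min, from then on at 40 °C
- Friday's: temperature 40 °C
- Wednesday's: temperature 60 °C

    partner + left-handed substrate → left-handed product (k1 = 0.80 L mol⁻¹ min⁻¹, Ea1 = 66.0 kJ mol⁻¹)
    partner + right-handed substrate → right-handed product (k2 = 0.043 L mol⁻¹ min⁻¹, Ea2 = 61.0 kJ mol⁻¹)
    left-handed substrate ⇌ right-handed substrate (k3 = 0.038 min⁻¹, Ea3 = 88.0 kJ mol⁻¹)
    partner ⇌ dormant form (K4 = 0.12, k4 = 0.14 min⁻¹, Ea4 = 109 kJ mol⁻¹, ΔH4 = −55.0 kJ mol⁻¹)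
    partner → decomposed reagent (k5 = 0.057 min⁻¹, Ea5 = 100 kJ mol⁻¹)
    (constants at 60 °C)

- partner is single-handed; left-handed substrate and right-handed substrate are mirror images of each other, charged as a racemate, each of them at the stated concentration
- at 60 °C the constants are as listed, elsewhere as the activation energies and enthalpies make them
- an excess is the difference of the two amounts in percent of their sum
- an excess is below zero if the other one leads
- the handed part of partner does not stay in what it makes, so the products of the two hands are mirror images too

1. which flask leads in excess of left-handed product over right-handed product ("all alike" within 1.5 percentage points) (Saturday's / Friday's / Wednesday's / all alike)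
2. excess of left-handed product over right-handed product at the end, Saturday's
3. excess of left-handed product over right-handed product at the end, Friday's
4. excess of left-handed product over right-handed product at the end, Wednesday's

At 60 °C that quotient of the two rate constants was 18.6; this is the selectivity factor, and I carried it through. At 40 °C it fell to 16.6, lower, since step one loses 4.6 in speed on cooling and step two 4.1.

Before much has reacted, the excess at 60 °C is 89.8%, but the left-handed substrate thins out, so I worked with fractions left. Both hands meet the same partner. If neither substrate turned into the other, the logarithm of the right-handed fraction left would therefore be the left-handed one divided by the factor. The excess then follows from the two fractions gone.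

For the left-handed fraction left I guessed a mean partner over the time, as a fraction of its charge:

- Wednesday's: mean 0.5, factor 18.6, left 26.7%, excess 82.9%
- Friday's: mean 0.7, factor 16.6, left 66.8%, excess 86.5%
- Saturday's: mean 0.7 while hot, then 0.5, factor 18.6, left 44.6%, excess 85.8%

Read downward, Wednesday's had a better factor than Friday's, yet in this reckoning it kept less left-handed substrate than the others, and its excess came out lowest. Friday's, with the poorer factor, was reckoned to keep the most and stood highest. Saturday's took the hot factor, as its hot part removes more left-handed substrate than its cold part. So I committed to Friday's, ahead of Saturday's by 0.70 percentage points and of Wednesday's by 3.6 points, with the turning of one substrate into the other struck out.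

The forecast also named Friday's, but with other numbers, 82%, 85% and 80% for Saturday's, Friday's and Wednesday's, holding that the right-handed product's share at higher temperature and the faster loss of partner at 60 °C “erode selectivity”.

The simulation gave 86.2%, 86.3% and 85.5% in that order: all alike. In Saturday's at 2.29 min, partner used left-handed substrate 3.1 times as fast as that substrate turned into right-handed substrate, forward step alone, so the path I struck out was running. Wednesday's ended with 43% of its left-handed substrate against my 26.7%; that fraction comes from a flask in which the substrates also turned into each other, and put into my formula with the factor 18.6, which strikes that turning out, it gives 85.6%.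

Saturday's neighbour charged with 5.50 equiv of partner kept 18% of its left-handed substrate, and the same factor gives 80.6% there. The simulation gave 80.1%.

Its constants are those of an exercise; the rest is arithmetic.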